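Locants: C1'–C7' run along the linalool-derived chain from the vinyl CH2; C11 and C10 are the enol ether carbons on rings A and B. The route cuts the tetrahydropyran O–C2' bond and the C1'–C11 bond together, so C11 enters as carbon monoxide. The key step exploits the C1'–C2'–C3' unit, in which C3', the methyl-bearing ether carbon, is what remains of the vinyl carbinol of (R)-linalool: in one flask palladium closes the tetrahydropyran from the C6' hydroxyl, inserts CO at C1' and closes a cis-fused γ-lactone onto the C3' oxygen, setting C2'. The precursor is an acyclic ene-triol with C5' mesylated for later oxetane closure from C7'.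

Key step: step 5

Remarks on the chemistry:
- Ring A is the prenylated resorcinol ring and ring B the 4-hydroxyphenyl ring.
- The configurations of 7 and 9 were checked against the target and need no correction: C3' is R from (R)-linalool, C2' and C6' are R, and C5' is R in the mesylate and becomes S on oxetane closure.
- The epoxidation needs the enantiomer of the common D-fructose-derived Shi ketone; it is assumed to be available (it can be made from L-sorbose).

Step 1
Reactants: 1 (R)-linalool
Product: 3 (3R,5E)-3,7-dimethylocta-1,5-diene-3,7-diol, via tertiary allylic hydroperoxide 2 (not isolated)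
Conditions: O2, tetraphenylporphyrin (cat.), visible light, CH2Cl2, 0 °C; then PPh3, 0 °C → rt; chromatography
Reagents that add atoms: oxygen, O=O
Why: The Schenck ene reaction of singlet oxygen attacks only the trisubstituted C6'=C7' alkene and should give the (E)-C5'=C6' tertiary hydroperoxide beside its secondary regioisomer in comparable amounts; PPh3 reduces the O–O bond, the regioisomeric diol is removed by chromatography, and C3' is not touched.

Step 2
Reactants: 3 (3R,5E)-3,7-dimethylocta-1,5-diene-3,7-diol
Product: 4 (2R)-1-[(2S,3R)-3-(2-hydroxypropan-2-yl)oxiran-2-yl]-2-methylbut-3-en-2-ol (trans epoxide, C5' S, C6' R)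
Conditions: ent-Shi ketone (L-fructose-derived, 30 mol%), 2KHSO5·KHSO4·K2SO4, K2CO3, Bu4NHSO4, MeCN/CH2(OMe)2, aq. Na2B4O7 buffer (pH 10.5), 0 °C
Reagents that add atoms: potassium peroxymonosulfate, [K+].[O-]S(=O)(=O)OO
Why: Shi asymmetric epoxidation, in which the chiral dioxirane reacts with the E-disubstituted alkene much faster than with the vinyl group and the spiro transition state of the ent-ketone sets C5' (S) and C6' (R) under catalyst control.

Step 3
Reactants: 4 the C5' S, C6' R epoxide
Product: 6 (3R,5R,6R)-3,7-dimethyloct-1-ene-3,5,6,7-tetraol, via C5' benzoate 5 (not isolated)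
Conditions: PhCO2H, Ti(OiPr)4, CH2Cl2, rt; aq. tartaric acid work-up; then K2CO3 (cat.), MeOH, rt
Reagents that add atoms: benzoic acid, OC(=O)c1ccccc1
Why: Titanium-assisted opening of a 2,3-epoxy alcohol by a carboxylic acid occurs at the carbon remote from the carbinol (C5'; C6' is also neopentyl) with inversion, giving the erythro C5'/C6' pair, and base-catalysed methanolysis then removes the benzoyl group without touching a stereocentre.

Step 4
Reactants: 6 (3R,5R,6R)-3,7-dimethyloct-1-ene-3,5,6,7-tetraol
Product: 7 (3R,5R,6R)-3,6,7-trihydroxy-3,7-dimethyloct-1-en-5-yl methanesulfonate (ene-triol C5' mesylate)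
Conditions: MsCl (1.05 equiv), 2,4,6-collidine, CH2Cl2, −20 → 0 °C
Reagents that add atoms: methanesulfonyl chloride, CS(=O)(=O)Cl
Why: Sterically controlled monosulfonylation should take the C5' hydroxyl, because the C6' hydroxyl sits next to the quaternary C7' and both tertiary alcohols are inert; the C–O bond is retained, so C5' stays R.

Step 5
Reactants: 7 ene-triol C5' mesylate; 8 carbon monoxide
Product: 9 (3aR,5R,6R,7aR)-5-(2-hydroxypropan-2-yl)-7a-methyl-2-oxohexahydro-2H-furo[3,2-b]pyran-6-yl methanesulfonate (cis-fused pyrano-γ-lactone; C2' R, C3' R, C5' R, C6' R)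
Conditions: PdCl2 (10 mol%), CuCl2 (3 equiv), NaOAc (3 equiv), CO (1 atm), AcOH, rt
Reagents that add atoms: carbon monoxide, [C-]#[O+]
Why: Divalent palladium (PdCl2) coordinates the C1'=C2' vinyl group and the C6' hydroxyl attacks the internal carbon C2' anti to the metal, closing the tetrahydropyran ring 6-exo-trig through a chair in which C(CH3)2OH, OMs, the C3' methyl and the new CH2Pd arm are equatorial and the C3' hydroxyl is axial. CO inserts into the C1'–Pd bond and the axial C3' hydroxyl captures the acylpalladium, closing the γ-lactone ring (5-exo-trig at the acyl carbon) and releasing zerovalent palladium, which CuCl2 reoxidises. The closest known reaction type is the PdCl2/CuCl2 intramolecular alkoxycarbonylation–lactonisation of alkene diols to cis-fused bicyclic lactones, here in its 6-exo form. The one new stereocentre, C2' (R), is controlled by the purchased C3' centre: oxypalladation is reversible and only the isomer with C1' cis to the C3' oxygen can lactonise, and that isomer is also the equatorial one. The step needs the C6' hydroxyl to react in preference to the other oxygens: the C7' hydroxyl could only close a seven-membered ring, the C3' hydroxyl is allylic and cannot reach C2', and the C5' oxygen, which would otherwise cyclise 5-exo, is masked as the mesylate. NaOAc buffers the HCl formed, so the tertiary vinyl carbinol and the mesylate should survive.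

Step 6
Reactants: 9 cis-fused pyrano-γ-lactone mesylate
Product: 10 oxetane-fused pyrano-γ-lactone (C5'–O–C7' oxetane cis-fused at C5'–C6' on the face of the lactone oxygen; C2' R, C3' R, C5' S, C6' R)
Conditions: NaH (1.1 equiv), THF, 0 → 45 °C
Reagents that add atoms: none
Why: Williamson etherification (4-exo-tet): the C7' alkoxide, the only free hydroxyl because the lactone ties up the C3' oxygen, displaces the trans C5' mesylate from the rear, so C5' inverts from R to S.

Step 7
Reactants: 11 4,6-dibromoresorcinol
Product: 12 1,5-dibromo-2,4-bis(triisopropylsilyloxy)benzene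
Conditions: TIPSCl (2.4 equiv), imidazole, DMF, 40 °C
Reagents that add atoms: triisopropylsilyl chloride, CC(C)[Si](Cl)(C(C)C)C(C)C
Why: Imidazole-promoted O-silylation of both phenols gives ethers that tolerate organolithium reagents and fall to fluoride at the end.

Step 8
Reactants: 12 1,5-dibromo-2,4-bis(triisopropylsilyloxy)benzene
Product: 14 1-bromo-5-(3-methylbut-2-en-1-yl)-2,4-bis(triisopropylsilyloxy)benzene, via monolithiated arene 13 (not isolated)
Conditions: n-BuLi (1.0 equiv), Et2O, −78 °C; then CuBr·SMe2 (10 mol%), prenyl bromide, −78 → 0 °C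
Reagents that add atoms: prenyl bromide, CC(C)=CCBr
Why: A single bromine–lithium exchange on the symmetric dibromide (the second is disfavoured in the anion, and the bulky silyl groups resist migration to carbon at −78 °C) followed by copper-assisted allylic alkylation at the primary carbon of prenyl bromide should give the linear prenyl arene.

Step 9
Reactants: 15 2-bromo-4-hydroxybenzoic acid
Product: 17 2-bromo-4-(triisopropylsilyloxy)benzoic acid, via silyl ester 16 (not isolated)
Conditions: TIPSCl (2.3 equiv), imidazole, DMF, rt; then AcOH/THF/H2O, rt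
Reagents that add atoms: triisopropylsilyl chloride, CC(C)[Si](Cl)(C(C)C)C(C)C
Why: Double silylation followed by selective hydrolysis of the far more labile silyl ester leaves the aryl silyl ether in place.

Step 10
Reactants: 17 2-bromo-4-(triisopropylsilyloxy)benzoic acid
Product: 18 2-bromo-4-(triisopropylsilyloxy)benzoyl chloride
Conditions: (COCl)2, DMF (cat.), CH2Cl2, 0 °C → rt; concentrated and used crude
Reagents that add atoms: oxalyl chloride, ClC(=O)C(=O)Cl
Why: Acid chloride formation through the Vilsmeier-type chloroiminium species is standard and mild enough for the aryl silyl ether.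

Step 11
Reactants: 14 ring A aryl bromide; 10 oxetane-fused lactone; 18 ring B acid chloride
Product: 21 keto ester (C11 ketone bearing ring A as its 2,4-bis(triisopropylsilyloxy)-5-prenylphenyl group; C3' oxygen acylated as the 2-bromo-4-(triisopropylsilyloxy)benzoate; oxetane–tetrahydropyran core unchanged), via aryllithium 19 (not isolated), via lithium keto-alkoxide 20 (not isolated)
Conditions: 14, t-BuLi (2 equiv), THF, −78 °C; 10 (1.0 equiv), −78 → −40 °C; 18 (1.3 equiv), −40 °C → rt
Reagents that add atoms: none
Why: Bromine–lithium exchange gives 19, which adds once to the lactone carbonyl because the tetrahedral lithium lactolate resists a second addition in the cold; on warming it opens to the keto tertiary alkoxide 20, which the acid chloride O-acylates (organolithium addition to a lactone followed by alkoxide acylation), with no stereocentre formed or touched.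

Step 12
Reactants: 21 keto ester
Product: 22 cyclic C10=C11 enol ether (six-membered O–C10=C11–C1'–C2'–C3' ring; ring B with ortho bromine on C10, ring A on C11; three silyl ethers)
Conditions: TiCl3, Zn dust, Et3N, DME, reflux; slow addition of 21 (high dilution)
Reagents that add atoms: none
Why: Low-valent titanium keto ester reductive coupling (McMurry–Fürstner type) joins the aryl ketone carbon C11 to the ester carbonyl carbon C10 within a six-membered ring and deoxygenates the titanium-bound intermediate to the enol ether, whose ring fixes rings A and B cis; Et3N tempers the Lewis acidity towards the oxetane and silyl ethers.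

Step 13
Reactants: 22 cyclic enol ether tris(silyl ether)
Product: 23 triphenol aryl bromide (22 with all three silyl groups removed)
Conditions: TBAF (3.3 equiv), THF, 0 °C; pH 7 buffer work-up
Reagents that add atoms: none
Why: Fluoride cleaves the three aryl silyl ethers under non-acidic conditions, which spares the enol ether, the oxetane and the prenyl phenol.

Step 14
Reactants: 23 triphenol aryl bromide
Product: 24 target CNP0102779.1
Conditions: CuI (20 mol%), N,N-dimethylglycine (40 mol%), Cs2CO3 (3 equiv), degassed 1,4-dioxane (0.005 M), 90 °C, Ar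
Reagents that add atoms: none
Why: Intramolecular Ullmann-type C–O coupling: the cis enol ether holds the ring A phenoxide ortho to C11 next to the ring B C–Br bond, so closure of the seven-membered oxepine should outrun intermolecular arylation of the other two phenoxides at high dilution.

Compound list
1 | (R)-linalool, (3R)-3,7-dimethylocta-1,6-dien-3-ol | C=C[C@](C)(O)CCC=C(C)C | starting material
2 | (3R,5E)-7-hydroperoxy-3,7-dimethylocta-1,5-dien-3-ol | C=C[C@](C)(O)C/C=C/C(C)(C)OO | intermediate (not isolated)
3 | (3R,5E)-3,7-dimethylocta-1,5-diene-3,7-diol | C=C[C@](C)(O)C/C=C/C(C)(C)O | intermediate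
4 | (2R)-1-[(2S,3R)-3-(2-hydroxypropan-2-yl)oxiran-2-yl]-2-methylbut-3-en-2-ol | C=C[C@](C)(O)C[C@@H]1O[C@H]1C(C)(C)O | intermediate
5 | (3R,5R,6R)-3,6,7-trihydroxy-3,7-dimethyloct-1-en-5-yl benzoate | C=C[C@](C)(O)C[C@@H](OC(=O)c1ccccc1)[C@@H](O)C(C)(C)O | intermediate (not isolated)
6 | (3R,5R,6R)-3,7-dimethyloct-1-ene-3,5,6,7-tetraol | C=C[C@](C)(O)C[C@@H](O)[C@@H](O)C(C)(C)O | intermediate
7 | (3R,5R,6R)-3,6,7-trihydroxy-3,7-dimethyloct-1-en-5-yl methanesulfonate | C=C[C@](C)(O)C[C@@H](OS(C)(=O)=O)[C@@H](O)C(C)(C)O | intermediate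
8 | carbon monoxide | [C-]#[O+] | starting material
9 | (3aR,5R,6R,7aR)-5-(2-hydroxypropan-2-yl)-7a-methyl-2-oxohexahydro-2H-furo[3,2-b]pyran-6-yl methanesulfonate | O=C1C[C@H]2O[C@@H](C(C)(C)O)[C@@H](C[C@@]2(C)O1)OS(C)(=O)=O | intermediate
10 | oxetane-fused pyrano-γ-lactone (C2' R, C3' R, C5' S, C6' R) | O=C1C[C@H]2O[C@@H]3[C@H](C[C@@]2(C)O1)OC3(C)C | intermediate
11 | 4,6-dibromoresorcinol | Oc1cc(O)c(Br)cc1Br | starting material
12 | 1,5-dibromo-2,4-bis(triisopropylsilyloxy)benzene | CC(C)[Si](Oc1cc(O[Si](C(C)C)(C(C)C)C(C)C)c(Br)cc1Br)(C(C)C)C(C)C | intermediate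
13 | [5-bromo-2,4-bis(triisopropylsilyloxy)phenyl]lithium | CC(C)[Si](Oc1cc(O[Si](C(C)C)(C(C)C)C(C)C)c(Br)cc1[Li])(C(C)C)C(C)C | intermediate (not isolated)
14 | 1-bromo-5-(3-methylbut-2-en-1-yl)-2,4-bis(triisopropylsilyloxy)benzene | CC(C)=CCc1cc(Br)c(O[Si](C(C)C)(C(C)C)C(C)C)cc1O[Si](C(C)C)(C(C)C)C(C)C | intermediate
15 | 2-bromo-4-hydroxybenzoic acid | OC(=O)c1ccc(O)cc1Br | starting material
16 | triisopropylsilyl 2-bromo-4-(triisopropylsilyloxy)benzoate | CC(C)[Si](OC(=O)c1ccc(O[Si](C(C)C)(C(C)C)C(C)C)cc1Br)(C(C)C)C(C)C | intermediate (not isolated)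
17 | 2-bromo-4-(triisopropylsilyloxy)benzoic acid | OC(=O)c1ccc(O[Si](C(C)C)(C(C)C)C(C)C)cc1Br | intermediate
18 | 2-bromo-4-(triisopropylsilyloxy)benzoyl chloride | ClC(=O)c1ccc(O[Si](C(C)C)(C(C)C)C(C)C)cc1Br | intermediate
19 | [5-(3-methylbut-2-en-1-yl)-2,4-bis(triisopropylsilyloxy)phenyl]lithium | CC(C)=CCc1cc([Li])c(O[Si](C(C)C)(C(C)C)C(C)C)cc1O[Si](C(C)C)(C(C)C)C(C)C | intermediate (not isolated)
20 | lithium C3' alkoxide of the ring A ketone (ring-opened adduct of 19 and 10) | CC(C)=CCc1cc(C(=O)C[C@H]2O[C@@H]3[C@H](C[C@@]2(C)O[Li])OC3(C)C)c(O[Si](C(C)C)(C(C)C)C(C)C)cc1O[Si](C(C)C)(C(C)C)C(C)C | intermediate (not isolated)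
21 | keto ester: ring A C11 ketone with C3' 2-bromo-4-(triisopropylsilyloxy)benzoate | CC(C)=CCc1cc(C(=O)C[C@H]2O[C@@H]3[C@H](C[C@@]2(C)OC(=O)c2ccc(O[Si](C(C)C)(C(C)C)C(C)C)cc2Br)OC3(C)C)c(O[Si](C(C)C)(C(C)C)C(C)C)cc1O[Si](C(C)C)(C(C)C)C(C)C | intermediate
22 | cyclic C10=C11 enol ether, tris(triisopropylsilyl) ether, ring B ortho bromide | Brc1cc(O[Si](C(C)C)(C(C)C)C(C)C)ccc1C1=C(c2cc(CC=C(C)C)c(O[Si](C(C)C)(C(C)C)C(C)C)cc2O[Si](C(C)C)(C(C)C)C(C)C)C[C@H]2O[C@@H]3[C@H](C[C@@]2(C)O1)OC3(C)C | intermediate
23 | triphenol aryl bromide (desilylated 22) | Brc1cc(O)ccc1C1=C(c2cc(CC=C(C)C)c(O)cc2O)C[C@H]2O[C@@H]3[C@H](C[C@@]2(C)O1)OC3(C)C | intermediate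
24 | CNP0102779.1 | CC(C)=CCc1cc2c(cc1O)Oc1cc(O)ccc1C1=C2C[C@H]2O[C@@H]3[C@H](C[C@@]2(C)O1)OC3(C)C | target

Total step count: 14. Longest linear sequence: 10 steps (steps 1–6 and 11–14, from (R)-linalool).

Steps most likely to fail

Step 5 (key step). What may go wrong: ionisation or allylic transposition of the tertiary vinyl carbinol, Wacker-type oxidation of the vinyl group, or slow oxypalladation because the neighbouring mesylate deactivates the C6' hydroxyl. The fallback sets out from 7 and comes back at 9, and it separates ring closure from carbonylation. Iodoetherification of 7 (I2, NaHCO3, MeCN, 0 °C) should close the same tetrahydropyran 6-exo through the chair with the CH2I arm equatorial, giving the iodomethyl tetrahydropyran F1 with that arm cis to the C3' hydroxyl. Atom-transfer carbonylation of this γ-iodo alcohol (CO under pressure, Pd(PPh3)4 cat., light, Et3N, DMAP) then inserts CO into the C1'–iodine bond and lactonises onto the C3' hydroxyl to give 9.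

Step 11. What may go wrong: acylation at the lactolate oxygen instead of the ring-opened alkoxide, incomplete acylation of the hindered tertiary alkoxide, or a second addition of the aryllithium. The fallback sets out from 10 and comes back at 21. Lactone 10 is opened with the chloromagnesium amide of N,O-dimethylhydroxylamine (MeONHMe·HCl, i-PrMgCl, THF, −20 °C) to the hydroxy Weinreb amide F2. Its magnesium alkoxide is acylated in the same flask with 18 (DMAP) to give the ester amide F3. The arylmagnesium bromide F4 (from 19 and MgBr2·OEt2) then adds to the Weinreb amide only, since the tertiary-alkyl ortho-bromobenzoate is too hindered and a Grignard reagent should not exchange with the aryl bromide; work-up gives 21.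

Step 12. What may go wrong: Lewis-acid opening of the oxetane, reductive loss of the aryl bromide, or arrest before deoxygenation when the tetrasubstituted alkene between two ortho-substituted aryl groups has to form. The fallback sets out from 21 and comes back at 22, making the same C10=C11 bond by an intramolecular Wittig olefination of the ester carbonyl under neutral or basic conditions. NaBH4 (MeOH/THF, 0 °C) reduces the aryl ketone to the benzylic alcohol F5 (C11 epimers, of no consequence). CBr4/PPh3 gives the benzylic bromide F6, and PPh3 in MeCN at 70 °C gives the phosphonium bromide F7. KOtBu in toluene (rt → 80 °C) then forms the benzylic ylide, which attacks the aryl ester carbonyl through a six-membered ring and expels Ph3P=O to give 22.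

Further compounds
F1 | step 5 | iodomethyl tetrahydropyran: C1' iodide with free C3' and C7' hydroxyls and C5' mesylate, configured at C2', C3', C5', C6' as in 9 | IC[C@H]1O[C@@H](C(C)(C)O)[C@@H](C[C@@]1(C)O)OS(C)(=O)=O
F2 | step 11 | hydroxy Weinreb amide from ring opening of 10 | CON(C)C(=O)C[C@H]1O[C@@H]2[C@H](C[C@@]1(C)O)OC2(C)C
F3 | step 11 | ester amide: F2 acylated at the C3' oxygen with 18 | CON(C)C(=O)C[C@H]1O[C@@H]2[C@H](C[C@@]1(C)OC(=O)c1ccc(O[Si](C(C)C)(C(C)C)C(C)C)cc1Br)OC2(C)C
F4 | step 11 | [5-(3-methylbut-2-en-1-yl)-2,4-bis(triisopropylsilyloxy)phenyl]magnesium bromide | CC(C)=CCc1cc([Mg]Br)c(O[Si](C(C)C)(C(C)C)C(C)C)cc1O[Si](C(C)C)(C(C)C)C(C)C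
F5 | step 12 | benzylic alcohol from reduction of 21 (C11 epimers) | CC(C)=CCc1cc(C(O)C[C@H]2O[C@@H]3[C@H](C[C@@]2(C)OC(=O)c2ccc(O[Si](C(C)C)(C(C)C)C(C)C)cc2Br)OC3(C)C)c(O[Si](C(C)C)(C(C)C)C(C)C)cc1O[Si](C(C)C)(C(C)C)C(C)C
F6 | step 12 | benzylic bromide (C11 epimers) | CC(C)=CCc1cc(C(Br)C[C@H]2O[C@@H]3[C@H](C[C@@]2(C)OC(=O)c2ccc(O[Si](C(C)C)(C(C)C)C(C)C)cc2Br)OC3(C)C)c(O[Si](C(C)C)(C(C)C)C(C)C)cc1O[Si](C(C)C)(C(C)C)C(C)C
F7 | step 12 | C11 triphenylphosphonium bromide (C11 epimers) | CC(C)=CCc1cc(C([P+](c4ccccc4)(c4ccccc4)c4ccccc4)C[C@H]2O[C@@H]3[C@H](C[C@@]2(C)OC(=O)c2ccc(O[Si](C(C)C)(C(C)C)C(C)C)cc2Br)OC3(C)C)c(O[Si](C(C)C)(C(C)C)C(C)C)cc1O[Si](C(C)C)(C(C)C)C(C)C.[Br-]
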